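**Retrosynthetic overview**

1. The target is reached by global O-debenzylation of its pentabenzyl ether (last step).
2. Both rings C and both C-4–C-3 bonds are cut in one operation. Carbene-generated acyl anion equivalents add first across a central alkyne (hydroacylation, first ring C), then to the β-carbon of the resulting enone (intramolecular Stetter, second ring C). The precursor is an acyclic bis(2-formylaryl) ether of a 1,4-diarylbut-2-yne-1,4-diol.
3. C-2 and C-2'' have opposite absolute sense (a "pseudo-meso" pair) and are installed beforehand as the two aryl propargyl ether centres. C-3 and C-3'' settle as the 2,3-trans epimers.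
4. The bis-ether comes from Mitsunobu inversion of a propargylic alcohol. That alcohol comes from asymmetric zinc alkynylation of 4-(benzyloxy)benzaldehyde with a terminal alkyne, itself made by copper-catalysed enantioconvergent propargylic etherification of a racemic propargylic acetate.
5. Ring order: rings A and B are bought as benzaldehydes; the two rings C are formed last, in one flask.

Target configuration planned for: (2S,3R,2''R,3''S), both rings 2,3-trans.

Assumption: the ligand antipodes named in steps 3 and 4 are the ones taken to give the drawn configurations; if the sense of induction proves opposite, the mirror-image ligand is used and nothing else changes.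

Note on descriptors: the ether-bearing carbons keep their spatial arrangement from steps 3 and 5 onward. Their R/S letters change between 7, 9–12 and 13 only because the CIP ranking of the neighbouring carbon changes (ethynyl < aryl < internal alkynyl).

**Route**

Step 1
Reactants: 1 2,4,6-trihydroxybenzaldehyde
Product: 2 2,4-bis(benzyloxy)-6-hydroxybenzaldehyde
Conditions: BnBr (2.1 equiv), K2CO3 (2.2 equiv), DMF, 0 °C to rt
Reagents that add atoms: benzyl bromide, BrCc1ccccc1
Why: Williamson etherification in which the 4-OH and one 2-OH are alkylated while the last ortho OH is held back by its hydrogen bond to the formyl group, leaving one chelated phenol free.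

Step 2
Reactants: 3 4-methoxybenzaldehyde; 4 ethynylmagnesium bromide
Product: 6 rac-1-(4-methoxyphenyl)prop-2-yn-1-yl acetate, via bromomagnesium alkoxide 5 (not isolated)
Conditions: THF, 0 °C; then Ac2O (1.5 equiv), 0 °C to rt; aq NH4Cl
Reagents that add atoms: acetic anhydride, CC(=O)OC(C)=O
Why: Grignard 1,2-addition followed by O-acylation of the magnesium alkoxide in the same flask; the centre is left racemic on purpose because the next step is enantioconvergent.

Step 3
Reactants: 6 rac-1-(4-methoxyphenyl)prop-2-yn-1-yl acetate; 2 2,4-bis(benzyloxy)-6-hydroxybenzaldehyde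
Product: 7 2,4-bis(benzyloxy)-6-{[(1S)-1-(4-methoxyphenyl)prop-2-yn-1-yl]oxy}benzaldehyde
Conditions: CuOTf·0.5C6H6 (5 mol%), 2,6-bis[(4R)-4-phenyl-4,5-dihydrooxazol-2-yl]pyridine (10 mol%), iPr2NEt (1.2 equiv), CH2Cl2, −20 °C
Reagents that add atoms: none
Why: Copper-catalysed enantioselective propargylic etherification (Nishibayashi type), in which both enantiomers of 6 converge on one catalyst-bound planar propargylic electrophile and the chiral pybox ligand directs the phenoxide of 2 to one face, setting the future C-2 of the methoxyphenyl half.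

Step 4
Reactants: 7 2,4-bis(benzyloxy)-6-{[(1S)-1-(4-methoxyphenyl)prop-2-yn-1-yl]oxy}benzaldehyde; 8 4-(benzyloxy)benzaldehyde
Product: 9 2,4-bis(benzyloxy)-6-{[(1R,4R)-4-[4-(benzyloxy)phenyl]-4-hydroxy-1-(4-methoxyphenyl)but-2-yn-1-yl]oxy}benzaldehyde
Conditions: Me2Zn (3 equiv), (S,S)-2,6-bis{[2-(hydroxydiphenylmethyl)pyrrolidin-1-yl]methyl}-4-methylphenol (20 mol%), Ph3P=O (40 mol%), 8 (2 equiv) present from the start, toluene, 0 to 4 °C; aq NH4Cl
Reagents that add atoms: none
Why: Catalytic asymmetric zinc alkynylide addition to an aldehyde (Trost ProPhenol alkynylation), where the dinuclear zinc catalyst sets the new carbinol centre (R) by catalyst control and the para-alkoxy aldehyde 8 reacts in preference to the di-ortho-substituted trioxygenated formyl group of 7.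

Step 5
Reactants: 9 2,4-bis(benzyloxy)-6-{[(1R,4R)-4-[4-(benzyloxy)phenyl]-4-hydroxy-1-(4-methoxyphenyl)but-2-yn-1-yl]oxy}benzaldehyde; 2 2,4-bis(benzyloxy)-6-hydroxybenzaldehyde
Product: 10 2,2'-{[(1R,4S)-4-[4-(benzyloxy)phenyl]-1-(4-methoxyphenyl)but-2-yne-1,4-diyl]bis(oxy)}bis[4,6-bis(benzyloxy)benzaldehyde]
Conditions: 2 (1.5 equiv), PPh3 (1.6 equiv), DIAD (1.6 equiv), toluene, −20 to 0 °C
Reagents that add atoms: none
Why: Mitsunobu etherification in which the acidic chelated phenol displaces the oxyphosphonium group by SN2 with inversion (4R to 4S), giving the future C-2'' of the hydroxyphenyl half; low temperature and a non-polar solvent suppress ionisation of this electron-rich benzylic propargylic centre.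

Step 6
Reactants: 10 2,2'-{[(1R,4S)-4-[4-(benzyloxy)phenyl]-1-(4-methoxyphenyl)but-2-yne-1,4-diyl]bis(oxy)}bis[4,6-bis(benzyloxy)benzaldehyde]
Product: 13 (2S,3R)-5,7-bis(benzyloxy)-3-{(2R,3S)-5,7-bis(benzyloxy)-2-[4-(benzyloxy)phenyl]-4-oxochroman-3-yl}-2-(4-methoxyphenyl)chroman-4-one, via 3-alkylideneflavanone 11 (not isolated), via isomeric 3-alkylideneflavanone 12 (not isolated)
Conditions: 3-mesityl-5,6,7,8-tetrahydro-4H-cyclohepta[d]thiazol-3-ium perchlorate (20 mol%), K2CO3 (40 mol%), THF, 70 °C, argon
Reagents that add atoms: none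
Why: Proposed new method: the thiazol-2-ylidene turns a formyl carbon into a catalyst-bound acyl anion equivalent that adds with its O–H across the tethered alkyne in a concerted 6-exo syn hydroacylation to give the E-enones 11 and 12 (either formyl group may start; both converge), and the second acyl anion equivalent then attacks the enone β-carbon in a 6-exo-trig Stetter reaction, joining two carbons that are both electrophilic in normal polarity; C-3 and C-3'' are both α to a ketone, so bond formation and protonation, backed by carbonate equilibration, give the diequatorial 2,3-trans arrangement in each ring dictated by the fixed C-2 and C-2'' centres; closest known reaction type is the carbene-catalysed hydroacylation of unactivated alkynes in salicylaldehyde propargyl ethers run as a hydroacylation–Stetter cascade, here with the Stetter step intramolecular onto a trisubstituted enone.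

Step 7
Reactants: 13 (2S,3R)-5,7-bis(benzyloxy)-3-{(2R,3S)-5,7-bis(benzyloxy)-2-[4-(benzyloxy)phenyl]-4-oxochroman-3-yl}-2-(4-methoxyphenyl)chroman-4-one
Product: 14 (2S,3R)-5,7-dihydroxy-3-[(2R,3S)-5,7-dihydroxy-2-(4-hydroxyphenyl)-4-oxochroman-3-yl]-2-(4-methoxyphenyl)chroman-4-one
Conditions: H2 (1 atm), 10% Pd/C, EtOAc/MeOH 1:1, rt
Reagents that add atoms: none
Why: Hydrogenolysis of the five benzyl aryl ethers under neutral conditions leaves the aryl methyl ether, the ketones and the cyclic C-2–O bonds intact and cannot epimerise any stereocentre.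

**Compound list**

1 | 2,4,6-trihydroxybenzaldehyde | O=Cc1c(O)cc(O)cc1O | starting material
2 | 2,4-bis(benzyloxy)-6-hydroxybenzaldehyde | O=Cc1c(O)cc(OCc2ccccc2)cc1OCc1ccccc1 | intermediate
3 | 4-methoxybenzaldehyde | COc1ccc(C=O)cc1 | starting material
4 | ethynylmagnesium bromide | C#C[Mg]Br | starting material
5 | bromomagnesium 1-(4-methoxyphenyl)prop-2-yn-1-olate (racemic) | COc1ccc(C(C#C)O[Mg]Br)cc1 | intermediate (not isolated)
6 | rac-1-(4-methoxyphenyl)prop-2-yn-1-yl acetate | COc1ccc(C(C#C)OC(C)=O)cc1 | intermediate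
7 | 2,4-bis(benzyloxy)-6-{[(1S)-1-(4-methoxyphenyl)prop-2-yn-1-yl]oxy}benzaldehyde | COc1ccc([C@H](C#C)Oc2cc(OCc3ccccc3)cc(OCc3ccccc3)c2C=O)cc1 | intermediate
8 | 4-(benzyloxy)benzaldehyde | O=Cc1ccc(OCc2ccccc2)cc1 | starting material
9 | 2,4-bis(benzyloxy)-6-{[(1R,4R)-4-[4-(benzyloxy)phenyl]-4-hydroxy-1-(4-methoxyphenyl)but-2-yn-1-yl]oxy}benzaldehyde | COc1ccc([C@H](C#C[C@H](O)c2ccc(OCc3ccccc3)cc2)Oc2cc(OCc3ccccc3)cc(OCc3ccccc3)c2C=O)cc1 | intermediate
10 | 2,2'-{[(1R,4S)-4-[4-(benzyloxy)phenyl]-1-(4-methoxyphenyl)but-2-yne-1,4-diyl]bis(oxy)}bis[4,6-bis(benzyloxy)benzaldehyde] | COc1ccc([C@H](C#C[C@@H](Oc2cc(OCc3ccccc3)cc(OCc3ccccc3)c2C=O)c2ccc(OCc3ccccc3)cc2)Oc2cc(OCc3ccccc3)cc(OCc3ccccc3)c2C=O)cc1 | intermediate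
11 | (2R,3E)-5,7-bis(benzyloxy)-3-{(2R)-2-[3,5-bis(benzyloxy)-2-formylphenoxy]-2-[4-(benzyloxy)phenyl]ethylidene}-2-(4-methoxyphenyl)chroman-4-one | COc1ccc([C@H]2Oc3cc(OCc4ccccc4)cc(OCc4ccccc4)c3C(=O)/C2=C/[C@@H](Oc2cc(OCc3ccccc3)cc(OCc3ccccc3)c2C=O)c2ccc(OCc3ccccc3)cc2)cc1 | intermediate (not isolated)
12 | (2S,3E)-5,7-bis(benzyloxy)-2-[4-(benzyloxy)phenyl]-3-{(2S)-2-[3,5-bis(benzyloxy)-2-formylphenoxy]-2-(4-methoxyphenyl)ethylidene}chroman-4-one | COc1ccc([C@H](/C=C2/C(=O)c3c(OCc4ccccc4)cc(OCc4ccccc4)cc3O[C@H]2c2ccc(OCc3ccccc3)cc2)Oc2cc(OCc3ccccc3)cc(OCc3ccccc3)c2C=O)cc1 | intermediate (not isolated)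
13 | (2S,3R)-5,7-bis(benzyloxy)-3-{(2R,3S)-5,7-bis(benzyloxy)-2-[4-(benzyloxy)phenyl]-4-oxochroman-3-yl}-2-(4-methoxyphenyl)chroman-4-one | COc1ccc([C@H]2Oc3cc(OCc4ccccc4)cc(OCc4ccccc4)c3C(=O)[C@@H]2[C@@H]2C(=O)c3c(OCc4ccccc4)cc(OCc4ccccc4)cc3O[C@H]2c2ccc(OCc3ccccc3)cc2)cc1 | intermediate
14 | (2S,3R)-5,7-dihydroxy-3-[(2R,3S)-5,7-dihydroxy-2-(4-hydroxyphenyl)-4-oxochroman-3-yl]-2-(4-methoxyphenyl)chroman-4-one | COc1ccc([C@H]2Oc3cc(O)cc(O)c3C(=O)[C@@H]2[C@@H]2C(=O)c3c(O)cc(O)cc3O[C@H]2c2ccc(O)cc2)cc1 | target

**Step count and risks**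

Total steps: 7. Longest linear sequence: 6 steps (3 → 6 → 7 → 9 → 10 → 13 → 14; phenol 2 from step 1 enters twice).

Most likely to fail, first: step 6. The formyl groups are di-ortho-substituted and very electron-rich, so formation of the acyl anion equivalent may be slow. The internal alkyne is flanked by two branched carbons. Base could isomerise the propargylic ether centres of 10 or the γ-position of 11 and 12, or open a finished ring by retro-oxa-Michael reaction. The fallback sets out from 10 and replaces the carbene-mediated alkyne hydroacylation by a base-free hydroacylation under cationic monovalent rhodium catalysis ([Rh(cod)2]BF4 with 1,2-bis(diphenylphosphino)ethane, acetone/CH2Cl2, rt to 40 °C). This runs through formyl C–H oxidative addition, syn insertion of the alkyne and reductive elimination, assisted by chelation of the ether oxygen, and gives the mixture of 11 and 12, which is now isolated. The second ring is then closed in a separate, milder Stetter reaction (2-mesityl-6,7-dihydro-5H-pyrrolo[2,1-c][1,2,4]triazol-2-ium chloride 20 mol%, iPr2NEt, toluene, rt), which returns to the route at 13. No new compound is made.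

Second: step 5. The carbinol carbon is benzylic, propargylic and para-alkoxy-activated, so partial ionisation would erode the C-2'' configuration (giving the diastereomeric biflavanone after step 6), and SN2' attack would give an allenyl ether. The fallback forms the aryl–oxygen bond instead of the alkyl–oxygen bond, so the stereocentre is not touched. It sets out from 7 and 8. Commercial 2,4,6-trifluorobenzaldehyde is treated with BnOH/NaH (2 equiv, THF, 0 °C) to give 2,4-bis(benzyloxy)-6-fluorobenzaldehyde F1. Step 4 is repeated with the mirror-image (R,R)-ligand to give the epimeric alcohol 2,4-bis(benzyloxy)-6-{[(1R,4S)-4-[4-(benzyloxy)phenyl]-4-hydroxy-1-(4-methoxyphenyl)but-2-yn-1-yl]oxy}benzaldehyde F2. Its potassium alkoxide (KN(SiMe3)2, THF/DMF, −40 to 0 °C) displaces the fluoride of F1 ortho to the formyl group by SNAr with retention at carbon, which returns to the route at 10.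

Third: step 4. The alkynylzinc derived from 7 carries its own formyl group and may oligomerise, and the electron-rich aldehyde 8 is a slow acceptor. The fallback makes both carbinol centres before any formyl-bearing ring is attached. It sets out from 3 and 8. Aldehyde 3 is alkynylated with trimethylsilylacetylene (Me2Zn, the (R,R)-ligand, toluene) to (S)-1-(4-methoxyphenyl)-3-(trimethylsilyl)prop-2-yn-1-ol F3, which is desilylated (K2CO3, MeOH) to (R)-1-(4-methoxyphenyl)prop-2-yn-1-ol F4. F4 is added to 8 (Me2Zn, the (S,S)-ligand) to give (1S,4R)-4-[4-(benzyloxy)phenyl]-1-(4-methoxyphenyl)but-2-yne-1,4-diol F5. A double Mitsunobu etherification with two equivalents of 2 (PPh3, DIAD, toluene, −20 °C) inverts both centres and returns to the route at 10.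

**Further compounds**

F0 | step 6 | none | none
F1 | step 5 | 2,4-bis(benzyloxy)-6-fluorobenzaldehyde | O=Cc1c(F)cc(OCc2ccccc2)cc1OCc1ccccc1
F2 | step 5 | 2,4-bis(benzyloxy)-6-{[(1R,4S)-4-[4-(benzyloxy)phenyl]-4-hydroxy-1-(4-methoxyphenyl)but-2-yn-1-yl]oxy}benzaldehyde | COc1ccc([C@H](C#C[C@@H](O)c2ccc(OCc3ccccc3)cc2)Oc2cc(OCc3ccccc3)cc(OCc3ccccc3)c2C=O)cc1
F3 | step 4 | (S)-1-(4-methoxyphenyl)-3-(trimethylsilyl)prop-2-yn-1-ol | COc1ccc([C@@H](C#C[Si](C)(C)C)O)cc1
F4 | step 4 | (R)-1-(4-methoxyphenyl)prop-2-yn-1-ol | COc1ccc([C@@H](C#C)O)cc1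
F5 | step 4 | (1S,4R)-4-[4-(benzyloxy)phenyl]-1-(4-methoxyphenyl)but-2-yne-1,4-diol | COc1ccc([C@@H](C#C[C@H](O)c2ccc(OCc3ccccc3)cc2)O)cc1
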